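All runs are simulated from invented constants.

Amounts first, since you asked for a quick number and your hunch is more coupling partner.

- Wednesday's: starting material 0.050 M; coupling partner 0.125 M; capture agent 1 mM; protic impurity 5 mM; free catalyst 10 mM; second catalyst 0.11 mM; the very flask that is asked about, followed so far
- flask: starting material 0.050 M; coupling partner 0.125 M; capture agent 1.00 mM; protic impurity 5.00 mM; free catalyst 10 mM; second catalyst 0.11 mM; time 6.0 h

Wednesday's run (percent of the starting material charged)

| time / min | product / % | starting material / % |
|---|---|---|
| 25.0 | 22.2 | 59.2 |
| 40.0 | 29.9 | 50.7 |
| 60.0 | 40.2 | 42.1 |
| 120 | 58.7 | 26.5 |
| 180 | 69.6 | 17.9 |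
| 300 | 77.4 | 12.5 |

(each reading ± 0.5 percentage points)

- what is taken out of product is counted as made
- reactions considered so far: open intermediate + capture agent -> trapped intermediate; starting material + protic impurity -> quenched substrate; free catalyst -> spent catalyst; starting material + free catalyst <-> free catalyst + open intermediate; coupling partner + second catalyst + open intermediate -> second catalyst + product
- "the catalyst" is free catalyst with its forms; second catalyst is a second catalyst
- additions bring no volume worth counting

- north-west: at 6.0 h add coupling partner, 100% of the amount charged, then wait 2.0 h
- south-east: change nothing and wait 2.0 h more
- east: at 6.0 h add free catalyst, 100% of the amount charged, then wait 2.0 h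
- west: at 6.0 h take out 90% of the product then present, then wait 2.0 h

- product, in percent of the starting material first charged, at 6.0 h
- the option that brings most further product ("none" if no option brings more than 2 percentage points) (north-west / south-east / east / west / none)
- product present, with what was taken out counted in, in percent of the starting material first charged, after north-west
- product present, with what was taken out counted in, in percent of the starting material first charged, after east

Wednesday's run is this very flask. Its protic impurity can take 0.100 of the starting material, so I call the other 0.900 of the charge the pool. The pool left at any time is that less the product. Then count turnovers: take the natural log of the first pool over the pool left, as for a pseudo-first-order loss. The count reads 1.06 at 120 min, 1.48 at 180 min and 1.97 at 300 min.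

Its pace fell from 0.007135 min⁻¹ to 0.004015 min⁻¹, and I read that as free catalyst dying. Carrying the same fall forward gives 0.002260 min⁻¹. So the turnover count at 6.0 h, the one number I carry, is 2.10. That puts product at 79.0%.

Waiting adds about 1.6 percentage points, less than the margin. Your partner is not short: by my balance 0.684 of it stands at 6.0 h. Adding more pulls harder on the open intermediate, and the last reading leaves about 1.00 × 10⁻³ of the charge for that, within scatter. So I rate north-west near waiting. The coupling is written one-way, so I rate west the same as waiting.

A fresh charge of catalyst restarts the count. The first charge made 1.06 in 120 min. Scaled by partner, 0.684 against a mean of 0.883, that gives 0.819. By this reckoning east reaches 85.1%.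

The forecast says 79%, east as best, 81.2% after north-west and 86% after east, on the ground that “Fresh catalyst reopens the starting material”.

The flask gives 78.3%, with east best at 84.6% and north-west at 79.1%. Free catalyst stood at 0.351% of its charge at 360 min. Put into the count, 78.3% of product is 2.04 turnovers against my 2.10.

    open intermediate + capture agent → trapped intermediate (k = 0.522 L mol⁻¹ min⁻¹)
    starting material + protic impurity → quenched substrate (k = 2.02 L mol⁻¹ min⁻¹)
    free catalyst → spent catalyst (k = 0.0157 min⁻¹)
    starting material + free catalyst ⇌ free catalyst + open intermediate (K = 0.201, k = 28.4 L mol⁻¹ min⁻¹)
    coupling partner + second catalyst + open intermediate → second catalyst + product (k = 4890 L² mol⁻² min⁻¹)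

Now take the neighbour with 6.6 × 10⁻⁵ M of second catalyst, 0.600 of this charge. Scaling my count gives 1.26, so product near 64.5%. The simulation gives 68.7%, a count of 1.44. In that neighbour the count stands at 0.706 of the flask's, more than the second catalyst's 0.600.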